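**Retrosynth­etic overview**
- Feature: in ring A (anisole ring; C1 ether O, C2 OMe, C4 and C6 Br) the hydrogen-bearing C5 lies para to the C2 oxygen and between the two brominated carbons. A nitrogen group at C5 can therefore arrive with the ring, steer both bromines as NH2, and then be erased.
- 15 ⇐ 14 (O-debenzylation, ring B) ⇐ 12 (deamination at C5) ⇐ 11 (double ortho-bromination) ⇐ 10 ⇐ 9 (nitro reduction, O-methylation).
- 9 ⇐ aryloxyacetone 5 (supplies C1–C2–C3) + sodium nitromalonaldehyde 7 (supplies C4–C5–C6), by a [3+3] double aldol benzannulation that makes C1–C6 and C3–C4.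
- 5 ⇐ phenol 3 + chloroacetone, so the crowded diaryl ether oxygen is set by a plain O-alkylation. 3 ⇐ 2-(benzyloxy)phenol by ortho-then-para bromination, and 7 ⇐ mucobromic acid.
- Ring order: ring B is bought; ring A is the only ring formed (step 5).

Key step: step 5

**Remarks on the chemistry**
- Numbering: ring A has C1 (ether O), C2 (OMe), C3 H, C4 Br, C5 H, C6 Br. Ring B has C1' (ether O), C2' (OH), C4' and C6' Br.
- The target SMILES holds no stereodescriptor. Rotation about the diaryl ether bonds is taken as fast, so no stereochemical issue arises.
- Ring B is brominated ortho first and para second. In a one-pot double bromination, once C4 is filled the second bromine could go para to the benzyloxy group instead of ortho to OH.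

**Step 1**
Reactants: 1 2-(benzyloxy)phenol
Product: 2 2-(benzyloxy)-6-bromophenol
Conditions: Br2 (1.0 equiv), t-BuNH2 (2.0 equiv), toluene, −30 °C; then 1 in CH2Cl2, −78 °C → rt
Reagents that add atoms: bromine, BrBr
Why: Amine-mediated ortho-selective electrophilic bromination of a phenol, in which the N-bromoamine made from Br2 and t-BuNH2 delivers bromine inside a hydrogen-bonded pair with the phenol OH, so substitution should occur at C6, the only free ortho position, as is well known for guaiacol-type phenols.

**Step 2**
Reactants: 2 2-(benzyloxy)-6-bromophenol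
Product: 3 2-(benzyloxy)-4,6-dibromophenol
Conditions: NBS (1.05 equiv), MeCN, 0 °C → rt, dark
Reagents that add atoms: N-bromosuccinimide, O=C1CCC(=O)N1Br
Why: Electrophilic aromatic bromination in which the free OH is the dominant director and its para position C4 is open and unhindered, whereas C5 (para to OBn) is meta to OH and ortho to the C6 bromine, so the 4,6-pattern of ring B should result.

**Step 3**
Reactants: 3 2-(benzyloxy)-4,6-dibromophenol; 4 chloroacetone
Product: 5 1-[2-(benzyloxy)-4,6-dibromophenoxy]propan-2-one
Conditions: K2CO3, DMF, 50 °C
Reagents that add atoms: none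
Why: Williamson ether synthesis, in which K2CO3 fully deprotonates the acidic dibromophenol and the very reactive α-chloroketone offsets the two ortho substituents of the phenoxide, creating the C–O bond that becomes the diaryl ether link.

**Step 4**
Reactants: 6 mucobromic acid
Product: 7 sodium nitromalonaldehyde, Na[O2NC(CHO)2], collected as its monohydrate
Conditions: NaNO2 (excess), H2O/EtOH, 54 °C; cool to 0 °C, recrystallise from aq EtOH (small scale, shield, use promptly)
Reagents that add atoms: sodium nitrite, [Na+].[O-]N=O; water, O
Why: Classical preparation of this salt by vinylic addition–elimination, in which nitrite replaces the bromine on the carbon next to the formyl group, the other C–Br carbon is hydrolysed to the carbonyl level and the acid carbon leaves as CO2, so the stabilised nitro-enolate crystallises as an impact- and heat-sensitive sodium salt.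

**Step 5**
Reactants: 5 1-[2-(benzyloxy)-4,6-dibromophenoxy]propan-2-one; 7 sodium nitromalonaldehyde
Product: 9 2-[2-(benzyloxy)-4,6-dibromophenoxy]-4-nitrophenol, via open-chain sodium nitrodienolate 8 (not isolated)
Conditions: NaOH (1.5 equiv), EtOH/H2O, 0 °C → rt, 2–4 d; then aq HCl to pH 2
Reagents that add atoms: none
Why: Hydroxide enolises 5 at its more acidic aryloxymethylene carbon, which adds to one formyl group of 7 and loses water to give 8 (bond C1–C6). The methyl-side enolate of 8 then attacks the remaining formyl carbon in a 6-(enolendo)-exo-trig intramolecular aldol (bond C3–C4, closing ring A), and dehydration and tautomerisation of the cyclohexadienone give the nitrophenoxide, an irreversible aromatisation that drains the reversible aldol equilibria. The closest known reaction type is the classical condensation of sodium nitromalonaldehyde with ketones that have two enolisable α-carbons (acetone to 4-nitrophenol, dibenzyl ketone to 2,6-diphenyl-4-nitrophenol), here applied to an aryloxyacetone. No stereocentre is formed. No regiochemical choice exists, because the dialdehyde is symmetrical and both α-carbons of the ketone end up in the ring, so either order of bond formation puts the ketone carbon at C2 (OH), the aryloxy carbon at C1 and the nitro carbon para to OH at C5. The selectivity needed is cross-condensation over self-aldol of 5, which is favoured by the non-enolisable, doubly electrophilic partner, a slight excess of 7 and the ethanol co-solvent that keeps 5 in solution, while the aryl bromides and the benzyl ether are inert to cold dilute NaOH.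

**Step 6**
Reactants: 9 2-[2-(benzyloxy)-4,6-dibromophenoxy]-4-nitrophenol
Product: 10 1-(benzyloxy)-3,5-dibromo-2-(2-methoxy-5-nitrophenoxy)benzene
Conditions: MeI, K2CO3, DMF, rt
Reagents that add atoms: iodomethane, CI
Why: Williamson O-methylation (SN2) of the acidic 4-nitrophenol, which fixes the C2 oxygen of ring A as the methyl ether of the target while the ring B oxygen stays masked as the benzyl ether.

**Step 7**
Reactants: 10 1-(benzyloxy)-3,5-dibromo-2-(2-methoxy-5-nitrophenoxy)benzene
Product: 11 3-[2-(benzyloxy)-4,6-dibromophenoxy]-4-methoxyaniline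
Conditions: Fe powder, AcOH/EtOH/H2O, 70 °C
Reagents that add atoms: none
Why: Béchamp-type dissolving-metal reduction of the nitroarene, chosen because zerovalent iron in weak acid leaves the aryl bromides and the benzyl ether untouched, which catalytic hydrogenation would not.

**Step 8**
Reactants: 11 3-[2-(benzyloxy)-4,6-dibromophenoxy]-4-methoxyaniline
Product: 12 3-[2-(benzyloxy)-4,6-dibromophenoxy]-2,6-dibromo-4-methoxyaniline
Conditions: NBS (2.05 equiv), MeCN, −10 °C → rt, dark
Reagents that add atoms: N-bromosuccinimide, O=C1CCC(=O)N1Br
Why: Electrophilic aromatic bromination governed by the C5 amino group, whose para position C2 carries OMe, so both equivalents should go ortho, to C4 (also para to the aryloxy oxygen) and C6 (also ortho to it), while C3 is meta to nitrogen and ring B is deactivated by its two bromines.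

**Step 9**
Reactants: 12 3-[2-(benzyloxy)-4,6-dibromophenoxy]-2,6-dibromo-4-methoxyaniline
Product: 14 1-(benzyloxy)-3,5-dibromo-2-(2,4-dibromo-6-methoxyphenoxy)benzene, via arenediazonium hydrogen sulfate 13 (not isolated)
Conditions: NaNO2, H2SO4, AcOH/1,4-dioxane/H2O, 0–5 °C; then 50% aq H3PO2, 0 °C → rt
Reagents that add atoms: sodium nitrite, [Na+].[O-]N=O, and sulfuric acid, OS(=O)(=O)O (both appear only in 13; nothing but hydrogen stays in 14)
Why: Diazotisation followed by hydrodediazoniation with hypophosphorous acid (radical-chain reduction of the diazonium ion), the standard way to erase an amino group flanked by two halogens, as in the tribromoaniline to tribromobenzene conversion, which should leave C5–H while the aryl bromides and both ethers tolerate the cold acid.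

**Step 10**
Reactants: 14 1-(benzyloxy)-3,5-dibromo-2-(2,4-dibromo-6-methoxyphenoxy)benzene
Product: 15 3,5-dibromo-2-(2,4-dibromo-6-methoxyphenoxy)phenol (target)
Conditions: BCl3 (1 M in CH2Cl2, 2.5 equiv), pentamethylbenzene (3 equiv), CH2Cl2, −78 °C; aqueous quench
Reagents that add atoms: none
Why: Lewis-acid debenzylation with BCl3 and pentamethylbenzene as a non-basic benzyl-cation scavenger, which at −78 °C cleaves the aryl benzyl ether through its stabilised benzylic cation far faster than the aryl methyl ether and, unlike hydrogenolysis, spares the four C–Br bonds.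

**Compound list**
1 | 2-(benzyloxy)phenol | Oc1ccccc1OCc1ccccc1 | starting material
2 | 2-(benzyloxy)-6-bromophenol | Oc1c(Br)cccc1OCc1ccccc1 | intermediate
3 | 2-(benzyloxy)-4,6-dibromophenol | Oc1c(OCc2ccccc2)cc(Br)cc1Br | intermediate
4 | chloroacetone | CC(=O)CCl | starting material
5 | 1-[2-(benzyloxy)-4,6-dibromophenoxy]propan-2-one | CC(=O)COc1c(OCc2ccccc2)cc(Br)cc1Br | intermediate
6 | mucobromic acid (lactol form) | OC1OC(=O)C(Br)=C1Br | starting material
7 | sodium nitromalonaldehyde (SMILES of the anhydrous salt; delocalised anion) | [Na+].[O-]C=C(C=O)[N+](=O)[O-] | intermediate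
8 | sodium 4-[2-(benzyloxy)-4,6-dibromophenoxy]-2-nitro-5-oxohexa-1,3-dien-1-olate (delocalised anion, geometry not fixed; not isolated) | CC(=O)C(Oc1c(OCc2ccccc2)cc(Br)cc1Br)=CC(=C[O-])[N+](=O)[O-].[Na+] | intermediate
9 | 2-[2-(benzyloxy)-4,6-dibromophenoxy]-4-nitrophenol | Oc1ccc([N+](=O)[O-])cc1Oc1c(OCc2ccccc2)cc(Br)cc1Br | intermediate
10 | 1-(benzyloxy)-3,5-dibromo-2-(2-methoxy-5-nitrophenoxy)benzene | COc1ccc([N+](=O)[O-])cc1Oc1c(OCc2ccccc2)cc(Br)cc1Br | intermediate
11 | 3-[2-(benzyloxy)-4,6-dibromophenoxy]-4-methoxyaniline | COc1ccc(N)cc1Oc1c(OCc2ccccc2)cc(Br)cc1Br | intermediate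
12 | 3-[2-(benzyloxy)-4,6-dibromophenoxy]-2,6-dibromo-4-methoxyaniline | COc1cc(Br)c(N)c(Br)c1Oc1c(OCc2ccccc2)cc(Br)cc1Br | intermediate
13 | 3-[2-(benzyloxy)-4,6-dibromophenoxy]-2,6-dibromo-4-methoxybenzenediazonium hydrogen sulfate (not isolated) | COc1cc(Br)c([N+]#N)c(Br)c1Oc1c(OCc2ccccc2)cc(Br)cc1Br.OS(=O)(=O)[O-] | intermediate
14 | 1-(benzyloxy)-3,5-dibromo-2-(2,4-dibromo-6-methoxyphenoxy)benzene | COc1cc(Br)cc(Br)c1Oc1c(OCc2ccccc2)cc(Br)cc1Br | intermediate
15 | 3,5-dibromo-2-(2,4-dibromo-6-methoxyphenoxy)phenol | COc1cc(Br)cc(Br)c1Oc1c(O)cc(Br)cc1Br | target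

**Total step count:** 10. **Longest linear sequence:** 9 (steps 1–3 and 5–10; step 4 is a one-step branch).

**Steps most likely to fail**

1. **Step 5 (benzannulation).**
   - What may go wrong: the lipophilic ketone may stay out of the aqueous phase. Base-induced deformylation of the nitromalonaldehyde salt and self-aldol of the ketone may then outrun the double condensation.
   - Fallback, from 3 back to 10: Chan–Evans–Lam O-arylation of 3 with commercial (2-methoxy-5-nitrophenyl)boronic acid (Cu(OAc)2, pyridine, 4 Å molecular sieves, CH2Cl2, air, rt). This should give 10 directly and bypass 5, 7, 8 and 9.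
   - Why it should hold: the room-temperature copper coupling leaves aryl bromides alone and is proven on phenols flanked by two ortho halogens. It makes no compound outside the list (F0).

2. **Step 8 (double bromination).**
   - What may go wrong: the bromine source may oxidise the electron-rich 4-methoxyaniline ring towards quinone-imine material. The reaction may stall after the first bromination because C6 is wedged between the amine and the bulky aryloxy group. Bromine may also spill over to C3.
   - Fallback, from 11 back to 12: a staged, N-protected sequence.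
     - Acetylation (Ac2O, pyridine) would give N-{3-[2-(benzyloxy)-4,6-dibromophenoxy]-4-methoxyphenyl}acetamide F1.
     - Monobromination (NBS, MeCN) ortho to NHAc and para to the aryloxy oxygen would give N-{5-[2-(benzyloxy)-4,6-dibromophenoxy]-2-bromo-4-methoxyphenyl}acetamide F2.
     - Hydrolysis (KOH, EtOH/H2O, reflux) would free 5-[2-(benzyloxy)-4,6-dibromophenoxy]-2-bromo-4-methoxyaniline F3.
     - This less oxidisable amine would take the last bromine at its only free ortho position C6 (Br2, 1 equiv, NaOAc, AcOH) to give 12.

3. **Step 9 (deamination).**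
   - What may go wrong: diazotisation of the weakly basic, poorly soluble amine may be incomplete. The acid medium may erode the benzyl ether. Nitrogen may be replaced by water, or azo coupling may compete with hydrogen transfer.
   - Fallback, from 12 back to 14: replace nitrogen by iodine and then remove the iodine by metalation.
     - Sandmeyer-type diazotisation–iodination under mild conditions (p-TsOH·H2O, NaNO2, KI, MeCN, rt) would give 1-(benzyloxy)-3,5-dibromo-2-(2,4-dibromo-3-iodo-6-methoxyphenoxy)benzene F4.
     - Iodine-selective halogen–magnesium exchange (i-PrMgCl·LiCl, THF, −40 °C) followed by a MeOH quench would give 14. The temperature is kept low so that the ortho-bromoarylmagnesium species does not eliminate to an aryne.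

**Further compounds**
F0 | step 5 | none | none
F1 | step 8 | N-{3-[2-(benzyloxy)-4,6-dibromophenoxy]-4-methoxyphenyl}acetamide | COc1ccc(NC(C)=O)cc1Oc1c(OCc2ccccc2)cc(Br)cc1Br
F2 | step 8 | N-{5-[2-(benzyloxy)-4,6-dibromophenoxy]-2-bromo-4-methoxyphenyl}acetamide | COc1cc(Br)c(NC(C)=O)cc1Oc1c(OCc2ccccc2)cc(Br)cc1Br
F3 | step 8 | 5-[2-(benzyloxy)-4,6-dibromophenoxy]-2-bromo-4-methoxyaniline | COc1cc(Br)c(N)cc1Oc1c(OCc2ccccc2)cc(Br)cc1Br
F4 | step 9 | 1-(benzyloxy)-3,5-dibromo-2-(2,4-dibromo-3-iodo-6-methoxyphenoxy)benzene | COc1cc(Br)c(I)c(Br)c1Oc1c(OCc2ccccc2)cc(Br)cc1Br
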